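**Plan**

- Retrosynthesis: the benzyl ethers on O2' and O4' of ring B are cut first; the C6–O and C8–O bonds of ring A go back through C–Br to C–H and the O5/O7 methyls are removed, leaving a 5,7-dihydroxyflavone. Ring A is then opened at C4a–C5, the keto ester arm is cut at its bond to the lateral pyranone carbon, and the 4-pyranone is cut into acetylacetone and a ring B benzoate.
- Forward: ring B is bought as a benzaldehyde and converted into the 2,4-dibenzyloxy-5-methoxybenzoate; ring C is closed by cyclodehydration of a 1,3,5-triketone; the 3-oxobutanoate arm is attached; ring A is closed last by Claisen condensation; C6 and C8 are then oxygenated and the benzyl groups removed.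
- Enabling feature: in ring A the oxygens on C5, C7 and C8a (the ring oxygen O1) sit on alternate carbons, the acetate (phloroglucinol) pattern. C5–C8 can therefore be a methyl 3-oxobutanoate chain on pyranone C2 (the later C8a), with pyranone C3 (the later C4a) as nucleophile and the ester carbon (the later C5) as electrophile. The C6 and C8 oxygens do not fit this pattern and are added afterwards.
- Stereochemistry: the target has no stereocentre and no configured double bond, so nothing has to be controlled.

Key step: step 8

Remark on the chemistry: the triketone and the β-keto ester are drawn as keto tautomers although both should be largely enolised, and 3-benzyloxy-4-methoxybenzaldehyde (O-benzylisovanillin) is taken as a catalogue compound.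

**Route**

Step 1
Reactants: 1 3-benzyloxy-4-methoxybenzaldehyde
Product: 3 3-benzyloxy-4-methoxyphenol, via 3-benzyloxy-4-methoxyphenyl formate 2 (not isolated)
Conditions: mCPBA, CH2Cl2, 0 °C to rt; NaHCO3 wash; then K2CO3 (cat.), MeOH, rt
Reagents that add atoms: mCPBA, OOC(=O)c1cccc(Cl)c1
Why: Baeyer–Villiger oxidation, in which the electron-rich 3,4-dialkoxyphenyl group migrates in preference to hydride, followed by base-catalysed transesterification of the aryl formate to the phenol.

Step 2
Reactants: 3 3-benzyloxy-4-methoxyphenol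
Product: 4 2,4-dibenzyloxy-1-methoxybenzene
Conditions: BnBr, K2CO3, DMF, 60 °C
Reagents that add atoms: benzyl bromide, BrCc1ccccc1
Why: Williamson ether synthesis of a phenoxide with a primary benzylic bromide.

Step 3
Reactants: 4 2,4-dibenzyloxy-1-methoxybenzene
Product: 5 1-bromo-2,4-dibenzyloxy-5-methoxybenzene
Conditions: NBS (1.0 equiv), MeCN, 0 °C, dark
Reagents that add atoms: N-bromosuccinimide, BrN1C(=O)CCC1=O
Why: Electrophilic aromatic bromination at C5 of 4, which is para to the 2-benzyloxy group, ortho to the 4-benzyloxy group and unhindered, as in the bromination of 1,2,4-trimethoxybenzene.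

Step 4
Reactants: 5 1-bromo-2,4-dibenzyloxy-5-methoxybenzene
Product: 6 methyl 2,4-dibenzyloxy-5-methoxybenzoate
Conditions: Pd(OAc)2 (2 mol %), Xantphos (2 mol %), CO (1 atm), MeOH, Et3N, 70 °C
Reagents that add atoms: carbon monoxide, [C-]#[O+]; methanol, CO
Why: Palladium-catalysed alkoxycarbonylation of an aryl bromide (oxidative addition to zerovalent palladium, CO insertion, methanolysis of the acylpalladium), for which the wide-bite-angle ligand allows atmospheric pressure with electron-rich ortho-substituted bromides.

Step 5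
Reactants: 6 methyl 2,4-dibenzyloxy-5-methoxybenzoate; 7 acetylacetone (pentane-2,4-dione)
Product: 8 1-(2,4-dibenzyloxy-5-methoxyphenyl)hexane-1,3,5-trione
Conditions: 7 (1.5 equiv), NaH (4 equiv), DME, reflux; then cold 1 M HCl
Reagents that add atoms: none
Why: Claisen-type aroylation of a β-diketone dianion at its terminal carbon, driven by deprotonation of the more acidic triketone, as established for acetylacetone and electron-rich methyl benzoates under NaH in refluxing DME.

Step 6
Reactants: 8 1-(2,4-dibenzyloxy-5-methoxyphenyl)hexane-1,3,5-trione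
Product: 9 2-(2,4-dibenzyloxy-5-methoxyphenyl)-6-methyl-4H-pyran-4-one
Conditions: p-TsOH·H2O (0.2 equiv), toluene, reflux, Dean–Stark trap
Reagents that add atoms: none
Why: Acid-catalysed cyclodehydration of a 1,3,5-triketone to a 4-pyranone; catalytic sulfonic acid should spare the aryl benzyl ethers, and with the ortho oxygen of ring B etherified no chromone can form instead.

Step 7
Reactants: 9 2-(2,4-dibenzyloxy-5-methoxyphenyl)-6-methyl-4H-pyran-4-one; 10 methyl malonyl chloride (methyl 3-chloro-3-oxopropanoate)
Product: 11 methyl 4-[6-(2,4-dibenzyloxy-5-methoxyphenyl)-4-oxo-4H-pyran-2-yl]-3-oxobutanoate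
Conditions: LiN(SiMe3)2 (2.2 equiv), THF, −78 °C; then 10 (1.2 equiv), −78 to −40 °C; aq. NH4Cl
Reagents that add atoms: none
Why: Lateral (vinylogous) deprotonation of the ring methyl group of a 2-methyl-4-pyranone and C-acylation of the dienolate at the exocyclic carbon by an acid chloride, the second equivalent of base being taken up by the more acidic β-keto ester product.

Step 8
Reactants: 11 methyl 4-[6-(2,4-dibenzyloxy-5-methoxyphenyl)-4-oxo-4H-pyran-2-yl]-3-oxobutanoate
Product: 12 2-(2,4-dibenzyloxy-5-methoxyphenyl)-5,7-dihydroxy-4H-chromen-4-one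
Conditions: Mg(OMe)2 (5 equiv), MeOH, 50 °C; then 1 M HCl
Reagents that add atoms: none
Why: Proposed new method: Mg(OMe)2 should deprotonate the chain methylene next to the pyranone to give a magnesium dienolate conjugated through the ring C2=C3 bond to the ring carbonyl, which places nucleophilic character on pyranone C3; this carbon adds to the ester carbonyl, methoxide leaves, and two enolisations turn the new carbocycle into the aromatic 5,7-diol, held as the magnesium chelate of the 5-oxide and the C4 carbonyl. The closest known reactions are the base- or Mg(OMe)2-mediated Claisen cyclisations of open-chain 3,5,7-triketo esters to acylphloroglucinols and the C-acylation of 4-pyranone dienolates; new here is the use of a pyranone α-carbon as the nucleophile of such a ring closure. Ring A closes in the 6-exo-trig mode and the bond formed is C4a–C5. No stereocentre is created. The step needs Claisen-type closure to prevail over aldol-type closure and O-acylation, and the pyranone secures this: the ring carbonyl lies trans to the side chain across the ring C2=C3 bond and cannot be reached by the malonyl methylene, attack of pyranone C3 on the chain ketone would give a four-membered ring, and no enol oxygen can reach the ester through a five- or six-membered ring, so the ester is the only electrophile that closes a six-membered ring. The remaining threat is conjugate opening of the pyranone by methoxide, which would unmask an open tetraketo ester with aldol options; magnesium chelation and a moderate temperature are meant to hold this back.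

Step 9
Reactants: 12 2-(2,4-dibenzyloxy-5-methoxyphenyl)-5,7-dihydroxy-4H-chromen-4-one
Product: 13 6,8-dibromo-2-(2,4-dibenzyloxy-5-methoxyphenyl)-5,7-dihydroxy-4H-chromen-4-one
Conditions: NBS (2.05 equiv), DMF, 0 °C
Reagents that add atoms: N-bromosuccinimide, BrN1C(=O)CCC1=O
Why: Electrophilic aromatic bromination at the two free positions of the phloroglucinol-type ring A, which with two free hydroxyls is far more nucleophilic than the ether-only ring B or C3, as in the 6,8-dibromination of chrysin.

Step 10
Reactants: 13 6,8-dibromo-2-(2,4-dibenzyloxy-5-methoxyphenyl)-5,7-dihydroxy-4H-chromen-4-one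
Product: 14 6,8-dibromo-2-(2,4-dibenzyloxy-5-methoxyphenyl)-5,7-dimethoxy-4H-chromen-4-one
Conditions: MeI (excess), K2CO3, DMF, 50 °C
Reagents that add atoms: iodomethane, CI
Why: Williamson O-methylation, run warm with excess MeI because the 5-hydroxyl is hydrogen-bonded to the C4 carbonyl; C-methylation is excluded because C6 and C8 carry bromine.

Step 11
Reactants: 14 6,8-dibromo-2-(2,4-dibenzyloxy-5-methoxyphenyl)-5,7-dimethoxy-4H-chromen-4-one
Product: 15 2-(2,4-dibenzyloxy-5-methoxyphenyl)-5,6,7,8-tetramethoxy-4H-chromen-4-one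
Conditions: NaOMe (excess), CuBr (0.3 equiv), MeOH–DMF, 110 °C
Reagents that add atoms: sodium methoxide, [Na+].[O-]C
Why: Copper-catalysed Ullmann-type methoxylation of aryl bromides, the established way to turn 6- and 8-bromo-5,7-dimethoxyflavones into polymethoxyflavones.

Step 12
Reactants: 15 2-(2,4-dibenzyloxy-5-methoxyphenyl)-5,6,7,8-tetramethoxy-4H-chromen-4-one
Product: 16 2-(2,4-dihydroxy-5-methoxyphenyl)-5,6,7,8-tetramethoxy-4H-chromen-4-one (CNP0237834.0)
Conditions: H2 (1 atm), 10% Pd/C, EtOAc–MeOH, rt
Reagents that add atoms: none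
Why: Catalytic hydrogenolysis of benzyl aryl ethers, which should leave the methyl ethers and the flavone C2=C3 bond untouched at atmospheric pressure and avoids the Lewis acids that would cleave the 5-methoxy group.

**Compound list**

1 | 3-benzyloxy-4-methoxybenzaldehyde | COc1ccc(C=O)cc1OCc1ccccc1 | starting material
2 | 3-benzyloxy-4-methoxyphenyl formate | COc1ccc(OC=O)cc1OCc1ccccc1 | intermediate
3 | 3-benzyloxy-4-methoxyphenol | COc1ccc(O)cc1OCc1ccccc1 | intermediate
4 | 2,4-dibenzyloxy-1-methoxybenzene | COc1ccc(OCc2ccccc2)cc1OCc1ccccc1 | intermediate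
5 | 1-bromo-2,4-dibenzyloxy-5-methoxybenzene | COc1cc(Br)c(OCc2ccccc2)cc1OCc1ccccc1 | intermediate
6 | methyl 2,4-dibenzyloxy-5-methoxybenzoate | COC(=O)c1cc(OC)c(OCc2ccccc2)cc1OCc1ccccc1 | intermediate
7 | acetylacetone | CC(=O)CC(C)=O | starting material
8 | 1-(2,4-dibenzyloxy-5-methoxyphenyl)hexane-1,3,5-trione | CC(=O)CC(=O)CC(=O)c1cc(OC)c(OCc2ccccc2)cc1OCc1ccccc1 | intermediate
9 | 2-(2,4-dibenzyloxy-5-methoxyphenyl)-6-methyl-4H-pyran-4-one | Cc1cc(=O)cc(-c2cc(OC)c(OCc3ccccc3)cc2OCc2ccccc2)o1 | intermediate
10 | methyl malonyl chloride | COC(=O)CC(=O)Cl | starting material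
11 | methyl 4-[6-(2,4-dibenzyloxy-5-methoxyphenyl)-4-oxo-4H-pyran-2-yl]-3-oxobutanoate | COC(=O)CC(=O)Cc1cc(=O)cc(-c2cc(OC)c(OCc3ccccc3)cc2OCc2ccccc2)o1 | intermediate
12 | 2-(2,4-dibenzyloxy-5-methoxyphenyl)-5,7-dihydroxy-4H-chromen-4-one | Oc1cc(O)c2c(c1)oc(-c1cc(OC)c(OCc3ccccc3)cc1OCc1ccccc1)cc2=O | intermediate
13 | 6,8-dibromo-2-(2,4-dibenzyloxy-5-methoxyphenyl)-5,7-dihydroxy-4H-chromen-4-one | Oc1c(Br)c(O)c2c(c1Br)oc(-c1cc(OC)c(OCc3ccccc3)cc1OCc1ccccc1)cc2=O | intermediate
14 | 6,8-dibromo-2-(2,4-dibenzyloxy-5-methoxyphenyl)-5,7-dimethoxy-4H-chromen-4-one | COc1c(Br)c(OC)c2c(c1Br)oc(-c1cc(OC)c(OCc3ccccc3)cc1OCc1ccccc1)cc2=O | intermediate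
15 | 2-(2,4-dibenzyloxy-5-methoxyphenyl)-5,6,7,8-tetramethoxy-4H-chromen-4-one | COc1c(OC)c(OC)c2c(c1OC)oc(-c1cc(OC)c(OCc3ccccc3)cc1OCc1ccccc1)cc2=O | intermediate
16 | 2-(2,4-dihydroxy-5-methoxyphenyl)-5,6,7,8-tetramethoxy-4H-chromen-4-one | COc1cc(-c2cc(=O)c3c(OC)c(OC)c(OC)c(OC)c3o2)c(O)cc1O | target

**Count and risks**

Total step count: 12. Longest linear sequence: 12 steps (from 1 to 16; 7 and 10 are bought).

Steps most likely to fail:

1. Step 8. The dienolate may fail to react through pyranone C3, and methoxide may instead open the pyranone by conjugate addition or cleave the β-keto ester by retro-Claisen methanolysis, so that ring A is not formed or the chain folds by other modes. Fallback with known chemistry, setting out from 6 and returning at 12: ester 6 would be saponified (LiOH, THF–H2O, then HCl) to 2,4-dibenzyloxy-5-methoxybenzoic acid F1, and this converted with oxalyl chloride and catalytic DMF into 2,4-dibenzyloxy-5-methoxybenzoyl chloride F2. The acid chloride would C-acylate the lithium polyanion of commercial 2,4,6-trihydroxyacetophenone (LiN(SiMe3)2, 4.5 equiv, THF, −78 °C to rt) to give 1-(2,4-dibenzyloxy-5-methoxyphenyl)-3-(2,4,6-trihydroxyphenyl)propane-1,3-dione F3. Cyclodehydration of this diketone (p-TsOH·H2O, AcOH–toluene, 80 °C) would give 12, where the route is rejoined at step 9.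

2. Step 7. Proton transfer from the acidic acid chloride to the dienolate (ketene formation) and O-acylation may outrun C-acylation at the exocyclic carbon. Fallback setting out from 9 and returning at 11: the lateral lithium dienolate of 9 (LiN(SiMe3)2, THF, −78 °C) would be acetylated with N-methoxy-N-methylacetamide, an acyl donor that carries no comparably acidic proton, to give 2-(2,4-dibenzyloxy-5-methoxyphenyl)-6-(2-oxopropyl)-4H-pyran-4-one F4. Its dianion (LiN(i-Pr)2, 3 equiv, THF, −78 to 0 °C) would then be carboxylated at the terminal methyl carbon with dimethyl carbonate, the standard terminal acylation of β-dicarbonyl dianions, to give 11.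

3. Step 11. Reductive loss of bromine and base-induced opening of ring C may compete with the slow C–O coupling at two positions that are each flanked by two ortho substituents. Fallback setting out from 14 and returning at 15: a double Miyaura borylation (B2pin2, KOAc, Pd(OAc)2, SPhos, dioxane, 100 °C) would give 2-(2,4-dibenzyloxy-5-methoxyphenyl)-5,7-dimethoxy-6,8-bis(4,4,5,5-tetramethyl-1,3,2-dioxaborolan-2-yl)-4H-chromen-4-one F5. Oxidation of both C–B bonds (NaBO3·4H2O, THF–H2O, rt) would give 2-(2,4-dibenzyloxy-5-methoxyphenyl)-6,8-dihydroxy-5,7-dimethoxy-4H-chromen-4-one F6, and O-methylation (MeI, K2CO3, DMF) would give 15.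

**Further compounds**

F1 | step 8 | 2,4-dibenzyloxy-5-methoxybenzoic acid | OC(=O)c1cc(OC)c(OCc2ccccc2)cc1OCc1ccccc1
F2 | step 8 | 2,4-dibenzyloxy-5-methoxybenzoyl chloride | ClC(=O)c1cc(OC)c(OCc2ccccc2)cc1OCc1ccccc1
F3 | step 8 | 1-(2,4-dibenzyloxy-5-methoxyphenyl)-3-(2,4,6-trihydroxyphenyl)propane-1,3-dione | O=C(CC(=O)c1c(O)cc(O)cc1O)c1cc(OC)c(OCc2ccccc2)cc1OCc1ccccc1
F4 | step 7 | 2-(2,4-dibenzyloxy-5-methoxyphenyl)-6-(2-oxopropyl)-4H-pyran-4-one | CC(=O)Cc1cc(=O)cc(-c2cc(OC)c(OCc3ccccc3)cc2OCc2ccccc2)o1
F5 | step 11 | 2-(2,4-dibenzyloxy-5-methoxyphenyl)-5,7-dimethoxy-6,8-bis(4,4,5,5-tetramethyl-1,3,2-dioxaborolan-2-yl)-4H-chromen-4-one | COc1c(B4OC(C)(C)C(C)(C)O4)c(OC)c2c(c1B5OC(C)(C)C(C)(C)O5)oc(-c6cc(OC)c(OCc7ccccc7)cc6OCc6ccccc6)cc2=O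
F6 | step 11 | 2-(2,4-dibenzyloxy-5-methoxyphenyl)-6,8-dihydroxy-5,7-dimethoxy-4H-chromen-4-one | COc1c(O)c(OC)c2c(c1O)oc(-c1cc(OC)c(OCc3ccccc3)cc1OCc1ccccc1)cc2=O
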